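I have no constants for these flasks, but I have the north-east run, so I count half-lives of free monomer and ask how much of what is lost can stand in chains.

| flask | free monomer | transfer agent | pre-initiator | remark | time |
|---|---|---|---|---|---|
| north-east | 0.50 M | 0.050 M | 15 mol% | run made earlier |  |
| Saturday's | 0.50 M | 0.0500 M | 10 mol% |  | 2.0 min |
| Sunday's | 0.80 M | 0.0500 M | 10 mol% |  | 2.0 min |

north-east run (percent of the free monomer charged)

| time / s | monomer in chains / % | free monomer / % |
|---|---|---|
| 10.0 | 0.9 | 94.1 |
| 15.0 | 1.4 | 90.1 |
| 25.0 | 3.0 | 83.2 |
| 30.0 | 4.4 | 79.0 |
| 40.0 | 7.6 | 72.1 |

(scatter of a reading: 0.3 percentage points)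

* which of the two ends with the longer chains by the average number of monomer units in a chain (chains begun, living or dead) ("neither" if they lie within 10%) (Saturday's / Sunday's / neither)
* average number of monomer units in a chain (chains begun, living or dead) at the end, Saturday's
* average number of monomer units in a chain (chains begun, living or dead) at the end, Sunday's

- the average divides the monomer in chains by the number of chains begun, living and dead together
- the analysis behind the earlier runs scatters by 0.3 percentage points, standard deviation
- the earlier runs do not show the number of chains; that part of a forecast is a guess
- no earlier run changes the charge of pre-initiator; that part of a forecast is a guess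

Treating the fall of free monomer as pseudo-first-order, I take its last reading, 72.1% of the charge left at 40.0 s, and get a half-life of free monomer of 84.8 s, a reading that carries the scatter, and its use at 10 mol% of pre-initiator or at 0.80 M is a guess. The 2.0 min of both flasks are then 1.42 half-lives, which on this reckoning leaves 37.5% and takes away 62.5% of the charge.

Two extreme flasks can be solved in the head. In the first, whatever monomer is lost stands in chains, which gives 62.5% of the charge. In the second, the share of lost monomer found in chains stays at its last reading, 27.2%, which gives 17.0%. I expect the real flask between them, because in the north-east run that share, as read with its scatter, rose from 15.3% at the first reading.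

If I guess one chain for each pre-initiator, the chains are 10 mol% of the charge, and the length lies between 1.70 and 6.25, so I commit to about 3.26 for Saturday's. Counted that way the two flasks tie in my reckoning, whereas a count set by the transfer agent makes Sunday's 1.60 times as long as Saturday's, so I lean to Sunday's.

The forecast says Sunday's, with 3.3 (2.2 to 7) and 5.2 (3.4 to 11), and warns: “The chain count is the largest uncertainty”.

The flask gives 3.52 for Saturday's and 4.82 for Sunday's, so Sunday's ends longer; Saturday's holds 23.1% of its charge in chains beside 44.8% as uncatalysed product, and 32.1% remains as free monomer against my 37.5%.

    free monomer + initiator → living end + monomer in chains (k = 0.0510 M⁻¹ s⁻¹)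
    free monomer + living end → monomer in chains + living end, rate k2*[living end]*[free monomer] (k = 0.150 M⁻¹ s⁻¹)
    living end + transfer agent → dead chain (kL = 0.00990 M⁻¹ s⁻¹)
    free monomer → uncatalysed product (k = 0.00590 s⁻¹)
    pre-initiator → initiator (k = 0.0280 s⁻¹)

Sunday's read at 50 s is 0.590 half-lives, so I expect 66.4% left and between 9.14% and 33.6% in chains. It gives 62.8% and 13.0%, with length 3.00, below the 3.52 of Saturday's at 2.0 min, so Sunday's read that early against Saturday's at its full time reverses the order of the two.

All runs stem from a simulated flask from invented constants; noise was put on by code.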